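**Retrosynthetic overview**

1. The target comes from the bis(benzyl) ether 15 by debenzylation, and 15 from the cyclohexa-1,4-diene 14 by dehydrogenation.
2. The strategy rests on ring E, the para-phenylene whose C1 is bonded to C2 of the 5,7-dihydroxychromone and whose C4 carries the ether oxygen on C8 of the methoxylated flavone, with C2, C3, C5 and C6 all CH. Its bonds C2–C3 and C1–C6 are disconnected by a Diels–Alder reaction into the 2-(flavon-8-yloxy)buta-1,3-diene 7 and the 2-ethynylchromone 13.
3. Diene 7 comes from the intact flavone 1: Elbs hydroxylation at C8, palladium-catalysed allylic etherification with vinyloxirane, then mesylation and elimination.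
4. Alkyne 13 comes from phloroacetophenone 8: dibenzylation, Claisen condensation with the silylpropiolate 10, cyclodehydration, desilylation.
5. Ring order: the pyranone ring of the second chromone (step 7), then ring E (step 9), aromatised in step 10; the three rings of flavone 1 are bought.

Key step: step 9

Assumption: flavone 1 is purchased; allylic ether 5 and mesylate 6 are carried as racemates, because their only stereocentre is destroyed in step 4.
Remark: the dienyl group is put on O8 by allylic etherification and elimination under non-oxidising conditions, because 3 is a para-hydroquinone that a coupling with Cu(OAc)2 (divalent copper) under air would be expected to oxidise to the flavone-5,8-quinone.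

**Route**

Step 1
Reactants: 1 5-hydroxy-7-methoxy-2-(4-methoxyphenyl)-4H-chromen-4-one
Product: 3 5,8-dihydroxy-7-methoxy-2-(4-methoxyphenyl)-4H-chromen-4-one, via potassium flavon-8-yl sulfate 2 (not isolated)
Conditions: K2S2O8, aq KOH, pyridine, 0 °C to rt; then HCl, Na2SO3, 90 °C
Reagents that add atoms: potassium peroxodisulfate, [K+].[K+].[O-]S(=O)(=O)OOS(=O)(=O)[O-]
Why: Elbs persulfate oxidation, in which the 5-phenoxide attacks a peroxide oxygen through C8, its only free para position, and acid hydrolysis of the aryl sulfate 2 should release the 8-hydroxyl, as established for 5-hydroxyflavones.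

Step 2
Reactants: 3 5,8-dihydroxy-7-methoxy-2-(4-methoxyphenyl)-4H-chromen-4-one; 4 2-vinyloxirane (butadiene monoxide, racemic)
Product: 5 5-hydroxy-8-[(1-hydroxybut-3-en-2-yl)oxy]-7-methoxy-2-(4-methoxyphenyl)-4H-chromen-4-one (racemic)
Conditions: Pd2(dba)3·CHCl3 (2 mol%), racemic DACH-phenyl Trost ligand (6 mol%), CH2Cl2, rt, Ar
Reagents that add atoms: none
Why: Tsuji–Trost allylic etherification of a vinyl epoxide, in which the zerovalent palladium catalyst opens 4 to a π-allyl alkoxide that deprotonates the free 8-hydroxyl (the 5-hydroxyl is held in a hydrogen bond to the C4 carbonyl) and the ion-paired phenoxide is delivered to the proximal allyl terminus to give the branched 1,2-adduct, the new stereocentre forming as a racemate with the racemic ligand.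

Step 3
Reactants: 5 5-hydroxy-8-[(1-hydroxybut-3-en-2-yl)oxy]-7-methoxy-2-(4-methoxyphenyl)-4H-chromen-4-one
Product: 6 2-{[5-hydroxy-7-methoxy-2-(4-methoxyphenyl)-4-oxo-4H-chromen-8-yl]oxy}but-3-en-1-yl methanesulfonate (racemic)
Conditions: MsCl (1.05 equiv), Et3N, CH2Cl2, −10 °C
Reagents that add atoms: methanesulfonyl chloride, CS(=O)(=O)Cl
Why: Sulfonylation through sulfene is fast at the primary alcohol, while the chelated 5-hydroxyl should stay free at low temperature, as in selective sulfonylations of 5-hydroxyflavones.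

Step 4
Reactants: 6 2-{[5-hydroxy-7-methoxy-2-(4-methoxyphenyl)-4-oxo-4H-chromen-8-yl]oxy}but-3-en-1-yl methanesulfonate
Product: 7 8-(buta-1,3-dien-2-yloxy)-5-hydroxy-7-methoxy-2-(4-methoxyphenyl)-4H-chromen-4-one
Conditions: KOtBu (2.5 equiv), THF, 0 °C, Ar; pH 7 buffer quench
Reagents that add atoms: none
Why: E2 elimination (the classical route from β-sulfonyloxy ethers to vinyl ethers): after the 5-hydroxyl is deprotonated, tert-butoxide removes the only β-hydrogen, which is allylic and α to oxygen, and mesylate leaves to give the conjugated 2-aryloxydiene.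

Step 5
Reactants: 8 1-(2,4,6-trihydroxyphenyl)ethan-1-one
Product: 9 1-[2,4-bis(benzyloxy)-6-hydroxyphenyl]ethan-1-one
Conditions: BnBr (2.1 equiv), K2CO3, DMF, 60 °C
Reagents that add atoms: benzyl bromide, BrCc1ccccc1
Why: Williamson etherification stops after two hydroxyls, because the last ortho-hydroxyl is deactivated by its hydrogen bond to the acetyl carbonyl, the standard selective protection of phloroacetophenone.

Step 6
Reactants: 9 1-[2,4-bis(benzyloxy)-6-hydroxyphenyl]ethan-1-one; 10 ethyl 3-(trimethylsilyl)prop-2-ynoate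
Product: 11 1-[2,4-bis(benzyloxy)-6-hydroxyphenyl]-5-(trimethylsilyl)pent-4-yne-1,3-dione
Conditions: LiN(SiMe3)2 (3.3 equiv), THF, −78 °C; then 10, −78 to 0 °C; 1 M HCl
Reagents that add atoms: none
Why: Crossed Claisen condensation of the phenoxide–enolate dianion with the ester, in which the silyl group shields the β-carbon of the propiolate so that attack should occur at the ester carbonyl, and deprotonation of the 1,3-diketone drives the reaction.

Step 7
Reactants: 11 1-[2,4-bis(benzyloxy)-6-hydroxyphenyl]-5-(trimethylsilyl)pent-4-yne-1,3-dione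
Product: 12 5,7-bis(benzyloxy)-2-[(trimethylsilyl)ethynyl]-4H-chromen-4-one
Conditions: H2SO4 (cat.), AcOH, 60 °C
Reagents that add atoms: none
Why: Acid-catalysed cyclodehydration as in flavone synthesis from 1-(2-hydroxyaryl)-1,3-diketones: the phenol adds to the protonated alkynyl ketone carbonyl in a 6-exo-trig closure and loss of water gives the 4-pyranone ring, while the silyl group hinders attack of the enol oxygen on the alkyne.

Step 8
Reactants: 12 5,7-bis(benzyloxy)-2-[(trimethylsilyl)ethynyl]-4H-chromen-4-one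
Product: 13 5,7-bis(benzyloxy)-2-ethynyl-4H-chromen-4-one
Conditions: TBAF (1.1 equiv), AcOH (1.5 equiv), THF, −20 to 0 °C
Reagents that add atoms: none
Why: Fluoride-induced protodesilylation of an alkynylsilane, buffered with acetic acid so that no basic nucleophile adds to the electrophilic ethynylchromone.

Step 9
Reactants: 7 8-(buta-1,3-dien-2-yloxy)-5-hydroxy-7-methoxy-2-(4-methoxyphenyl)-4H-chromen-4-one; 13 5,7-bis(benzyloxy)-2-ethynyl-4H-chromen-4-one
Product: 14 5,7-bis(benzyloxy)-2-(4-{[5-hydroxy-7-methoxy-2-(4-methoxyphenyl)-4-oxo-4H-chromen-8-yl]oxy}cyclohexa-1,4-dien-1-yl)-4H-chromen-4-one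
Conditions: 13 (1.5 equiv), BHT (5 mol%), toluene, 130 °C, sealed tube, Ar, dark
Reagents that add atoms: none
Why: Thermal, concerted and asynchronous [4+2] cycloaddition between the electron-rich 2-aryloxybutadiene of 7 (HOMO raised by the oxygen on its C2) and the alkyne of 13, whose LUMO is lowered by conjugation through C2=C3 of the pyranone to the C4 carbonyl, a vinylogous ynone. The closest known reaction type is the Diels–Alder reaction of 2-alkoxy-, 2-silyloxy- and 2-aryloxybutadienes with acetylenic ketones and esters, which gives 1-oxy-4-acylcyclohexa-1,4-dienes that are dehydrogenated to para-disubstituted benzenes. Ring E is closed as a six-membered carbocycle by intermolecular [4+2] annulation: the diene CH2 next to the oxygen-bearing carbon bonds to the terminal alkyne carbon (ring E C2–C3) and the other diene CH2 bonds to the chromone-bearing alkyne carbon (ring E C1–C6), suprafacially on both components. No stereocentre is created, since 14 has only sp2 carbons and two CH2 groups in the new ring. The step needs para regiochemistry, which follows from pairing the largest HOMO coefficient (the diene terminus adjacent to the oxygen-bearing carbon) with the largest LUMO coefficient (the terminal alkyne carbon, remote from the acceptor). It also needs reaction at the alkyne and not at a pyranone C2=C3 bond, which the substrate secures because those bonds are trisubstituted, part of the cross-conjugated 4-pyranone and far more hindered than the unsubstituted alkyne terminus; the excess of 13 and the radical inhibitor hold back dimerisation and polymerisation of the diene.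

Step 10
Reactants: 14 5,7-bis(benzyloxy)-2-(4-{[5-hydroxy-7-methoxy-2-(4-methoxyphenyl)-4-oxo-4H-chromen-8-yl]oxy}cyclohexa-1,4-dien-1-yl)-4H-chromen-4-one
Product: 15 5,7-bis(benzyloxy)-2-(4-{[5-hydroxy-7-methoxy-2-(4-methoxyphenyl)-4-oxo-4H-chromen-8-yl]oxy}phenyl)-4H-chromen-4-one
Conditions: DDQ (1.2 equiv), toluene, rt
Reagents that add atoms: none
Why: Dehydrogenation of a cyclohexa-1,4-diene by DDQ (hydride abstraction from a doubly allylic CH2, then proton loss) is driven by aromatisation and should proceed at room temperature, where benzyl ethers and the chelated phenol are inert.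

Step 11
Reactants: 15 5,7-bis(benzyloxy)-2-(4-{[5-hydroxy-7-methoxy-2-(4-methoxyphenyl)-4-oxo-4H-chromen-8-yl]oxy}phenyl)-4H-chromen-4-one
Product: 16 5,7-dihydroxy-2-(4-{[5-hydroxy-7-methoxy-2-(4-methoxyphenyl)-4-oxo-4H-chromen-8-yl]oxy}phenyl)-4H-chromen-4-one (CNP0259871.0)
Conditions: BCl3 (1 M in CH2Cl2, 8 equiv), pentamethylbenzene (8 equiv), CH2Cl2, −78 to −30 °C; then MeOH, aq HCl work-up
Reagents that add atoms: none
Why: Lewis acid debenzylation, in which BCl3 cleaves the two aryl benzyl ethers at low temperature and pentamethylbenzene traps the benzyl cation, while the aryl methyl ethers (neither peri to a carbonyl) and the diaryl ether should survive.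

**Compound list**

1 | 5-hydroxy-7-methoxy-2-(4-methoxyphenyl)-4H-chromen-4-one (5-hydroxy-7,4'-dimethoxyflavone) | COc1ccc(-c2cc(=O)c3c(O)cc(OC)cc3o2)cc1 | starting material
2 | potassium 5-hydroxy-7-methoxy-2-(4-methoxyphenyl)-4-oxo-4H-chromen-8-yl sulfate | COc1ccc(-c2cc(=O)c3c(O)cc(OC)c(OS(=O)(=O)[O-])c3o2)cc1.[K+] | intermediate
3 | 5,8-dihydroxy-7-methoxy-2-(4-methoxyphenyl)-4H-chromen-4-one | COc1ccc(-c2cc(=O)c3c(O)cc(OC)c(O)c3o2)cc1 | intermediate
4 | 2-vinyloxirane (racemic) | C=CC1CO1 | starting material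
5 | 5-hydroxy-8-[(1-hydroxybut-3-en-2-yl)oxy]-7-methoxy-2-(4-methoxyphenyl)-4H-chromen-4-one (racemic) | C=CC(CO)Oc1c(OC)cc(O)c2c(=O)cc(-c3ccc(OC)cc3)oc12 | intermediate
6 | 2-{[5-hydroxy-7-methoxy-2-(4-methoxyphenyl)-4-oxo-4H-chromen-8-yl]oxy}but-3-en-1-yl methanesulfonate (racemic) | C=CC(COS(C)(=O)=O)Oc1c(OC)cc(O)c2c(=O)cc(-c3ccc(OC)cc3)oc12 | intermediate
7 | 8-(buta-1,3-dien-2-yloxy)-5-hydroxy-7-methoxy-2-(4-methoxyphenyl)-4H-chromen-4-one | C=CC(=C)Oc1c(OC)cc(O)c2c(=O)cc(-c3ccc(OC)cc3)oc12 | intermediate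
8 | 1-(2,4,6-trihydroxyphenyl)ethan-1-one (2',4',6'-trihydroxyacetophenone) | CC(=O)c1c(O)cc(O)cc1O | starting material
9 | 1-[2,4-bis(benzyloxy)-6-hydroxyphenyl]ethan-1-one | CC(=O)c1c(O)cc(OCc2ccccc2)cc1OCc1ccccc1 | intermediate
10 | ethyl 3-(trimethylsilyl)prop-2-ynoate | CCOC(=O)C#C[Si](C)(C)C | starting material
11 | 1-[2,4-bis(benzyloxy)-6-hydroxyphenyl]-5-(trimethylsilyl)pent-4-yne-1,3-dione | C[Si](C)(C)C#CC(=O)CC(=O)c1c(O)cc(OCc2ccccc2)cc1OCc1ccccc1 | intermediate
12 | 5,7-bis(benzyloxy)-2-[(trimethylsilyl)ethynyl]-4H-chromen-4-one | C[Si](C)(C)C#Cc1cc(=O)c2c(OCc3ccccc3)cc(OCc3ccccc3)cc2o1 | intermediate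
13 | 5,7-bis(benzyloxy)-2-ethynyl-4H-chromen-4-one | C#Cc1cc(=O)c2c(OCc3ccccc3)cc(OCc3ccccc3)cc2o1 | intermediate
14 | 5,7-bis(benzyloxy)-2-(4-{[5-hydroxy-7-methoxy-2-(4-methoxyphenyl)-4-oxo-4H-chromen-8-yl]oxy}cyclohexa-1,4-dien-1-yl)-4H-chromen-4-one | COc1ccc(-c2cc(=O)c3c(O)cc(OC)c(OC4=CCC(=CC4)c4cc(=O)c5c(OCc6ccccc6)cc(OCc6ccccc6)cc5o4)c3o2)cc1 | intermediate
15 | 5,7-bis(benzyloxy)-2-(4-{[5-hydroxy-7-methoxy-2-(4-methoxyphenyl)-4-oxo-4H-chromen-8-yl]oxy}phenyl)-4H-chromen-4-one | COc1ccc(-c2cc(=O)c3c(O)cc(OC)c(Oc4ccc(-c5cc(=O)c6c(OCc7ccccc7)cc(OCc7ccccc7)cc6o5)cc4)c3o2)cc1 | intermediate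
16 | 5,7-dihydroxy-2-(4-{[5-hydroxy-7-methoxy-2-(4-methoxyphenyl)-4-oxo-4H-chromen-8-yl]oxy}phenyl)-4H-chromen-4-one | COc1ccc(-c2cc(=O)c3c(O)cc(OC)c(Oc4ccc(-c5cc(=O)c6c(O)cc(O)cc6o5)cc4)c3o2)cc1 | target

**Step count**

Total: 11 steps. Longest linear sequence: 7 steps (steps 1–4 then 9–11; the branch through steps 5–8 then 9–11 is equally long).

**Steps most likely to fail**

Step 9. The alkyne is activated only vinylogously, so cycloaddition may be slower than thermal dimerisation, polymerisation or hydrolysis of the diene. The fallback builds ring E from a purchased benzene ring; it sets out from 3 (with 9 as partner) and comes back at 15. Nucleophilic aromatic substitution of 4-fluorobenzaldehyde by the 8-phenoxide of 3 (K2CO3, DMF, 110 °C, Ar) should give 4-{[5-hydroxy-7-methoxy-2-(4-methoxyphenyl)-4-oxo-4H-chromen-8-yl]oxy}benzaldehyde F1. Claisen–Schmidt condensation of F1 with acetophenone 9 (KOH, EtOH/THF, rt) should give (E)-1-[2,4-bis(benzyloxy)-6-hydroxyphenyl]-3-(4-{[5-hydroxy-7-methoxy-2-(4-methoxyphenyl)-4-oxo-4H-chromen-8-yl]oxy}phenyl)prop-2-en-1-one F2. Oxidative cyclisation of F2 (I2 cat., DMSO, 120 °C) should then give 15.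

Step 7 (together with the condensation of step 6 that feeds it). The enol oxygen may close onto the alkyne to give a 4-pyranone in place of the chromone, or the enolate may add in conjugate fashion to the propiolate one step earlier. The fallback makes the chromone ring first and the alkyne last; it sets out from 9 and comes back at 13. Claisen condensation of 9 with diethyl oxalate (NaOEt, EtOH) should give ethyl 4-[2,4-bis(benzyloxy)-6-hydroxyphenyl]-2,4-dioxobutanoate F3, cyclised with HCl in EtOH to ethyl 5,7-bis(benzyloxy)-4-oxo-4H-chromene-2-carboxylate F4. Selective ester reduction (NaBH4, MeOH/THF, 0 °C) should give 5,7-bis(benzyloxy)-2-(hydroxymethyl)-4H-chromen-4-one F5. Oxidation with Dess–Martin periodinane (CH2Cl2, rt) should give 5,7-bis(benzyloxy)-4-oxo-4H-chromene-2-carbaldehyde F6. Homologation of F6 with the Bestmann–Ohira reagent (K2CO3, MeOH/THF, 0 °C) should then give 13.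

Step 2. The phenoxide may attack the distal allyl terminus to give the linear 1,4-adduct, the branched ether may be re-ionised by the catalyst and drift to the linear isomer, or the di-ortho-substituted phenol may react too slowly. The fallback forms the aryl–oxygen–vinyl bond by Ullmann-type coupling; it sets out from 3 and comes back at 7. Coupling of 3 with 3-bromobut-3-en-1-ol (CuI 10 mol%, N,N-dimethylglycine hydrochloride, Cs2CO3, 1,4-dioxane, 90 °C, Ar) should give 5-hydroxy-8-[(4-hydroxybut-1-en-2-yl)oxy]-7-methoxy-2-(4-methoxyphenyl)-4H-chromen-4-one F7. Mesylation (MsCl, Et3N, CH2Cl2, −10 °C) should give 3-{[5-hydroxy-7-methoxy-2-(4-methoxyphenyl)-4-oxo-4H-chromen-8-yl]oxy}but-3-en-1-yl methanesulfonate F8. E2 elimination of F8 through its allylic hydrogen (KOtBu, THF, 0 °C) should then give 7.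

**Further compounds**

F1 | step 9 | 4-{[5-hydroxy-7-methoxy-2-(4-methoxyphenyl)-4-oxo-4H-chromen-8-yl]oxy}benzaldehyde | COc1ccc(-c2cc(=O)c3c(O)cc(OC)c(Oc4ccc(C=O)cc4)c3o2)cc1
F2 | step 9 | (E)-1-[2,4-bis(benzyloxy)-6-hydroxyphenyl]-3-(4-{[5-hydroxy-7-methoxy-2-(4-methoxyphenyl)-4-oxo-4H-chromen-8-yl]oxy}phenyl)prop-2-en-1-one | COc1ccc(-c2cc(=O)c3c(O)cc(OC)c(Oc4ccc(/C=C/C(=O)c5c(O)cc(OCc6ccccc6)cc5OCc5ccccc5)cc4)c3o2)cc1
F3 | step 7 | ethyl 4-[2,4-bis(benzyloxy)-6-hydroxyphenyl]-2,4-dioxobutanoate | CCOC(=O)C(=O)CC(=O)c1c(O)cc(OCc2ccccc2)cc1OCc1ccccc1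
F4 | step 7 | ethyl 5,7-bis(benzyloxy)-4-oxo-4H-chromene-2-carboxylate | CCOC(=O)c1cc(=O)c2c(OCc3ccccc3)cc(OCc3ccccc3)cc2o1
F5 | step 7 | 5,7-bis(benzyloxy)-2-(hydroxymethyl)-4H-chromen-4-one | OCc1cc(=O)c2c(OCc3ccccc3)cc(OCc3ccccc3)cc2o1
F6 | step 7 | 5,7-bis(benzyloxy)-4-oxo-4H-chromene-2-carbaldehyde | O=Cc1cc(=O)c2c(OCc3ccccc3)cc(OCc3ccccc3)cc2o1
F7 | step 2 | 5-hydroxy-8-[(4-hydroxybut-1-en-2-yl)oxy]-7-methoxy-2-(4-methoxyphenyl)-4H-chromen-4-one | C=C(CCO)Oc1c(OC)cc(O)c2c(=O)cc(-c3ccc(OC)cc3)oc12
F8 | step 2 | 3-{[5-hydroxy-7-methoxy-2-(4-methoxyphenyl)-4-oxo-4H-chromen-8-yl]oxy}but-3-en-1-yl methanesulfonate | C=C(CCOS(C)(=O)=O)Oc1c(OC)cc(O)c2c(=O)cc(-c3ccc(OC)cc3)oc12
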